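Readings and results are simulated with made-up constants; the scatter is artificial.

The plateau reader and the clock counter disagree about what stands in these flasks at the asked time.

| flask | substrate | target | temperature | remark | time |
|---|---|---|---|---|---|
| winter | 0.75 M | 0.075 M | −12 °C | run made earlier |  |
| dusk | 1.1 M | 0.075 M | 4 °C | run made earlier |  |
| dawn | 1.5 M | 0.037 M | −12 °C | run made earlier |  |
| violet | 1.5 M | 0.0750 M | −20 °C |  | 3.0 min |
| amber | 1.5 M | 0.0750 M | 10 °C |  | 3.0 min |

winter run (percent of the substrate charged)

| time / min | target / % | isomer of the product / % |
|---|---|---|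
| 0.500 | 48.7 | 60.3 |
| 1.00 | 21.7 | 88.1 |
| 1.50 | 14.0 | 94.5 |
| 2.00 | 13.0 | 97.7 |
| 2.50 | 12.8 | 97.6 |
| 3.00 | 11.9 | 98.0 |
| 4.00 | 12.4 | 98.3 |

dusk run (percent of the substrate charged)

| time / s | target / % | isomer of the product / % |
|---|---|---|
| 10.0 | 33.7 | 72.7 |
| 20.0 | 29.8 | 77.5 |
| 30.0 | 29.6 | 76.7 |
| 40.0 | 29.7 | 77.7 |
| 50.0 | 30.6 | 78.2 |
| 60.0 | 30.7 | 76.6 |
| 80.0 | 29.9 | 76.9 |

dawn run (percent of the substrate charged)

| time / min | target / % | isomer of the product / % |
|---|---|---|
| 0.667 | 31.3 | 70.7 |
| 1.33 | 14.5 | 88.4 |
| 2.00 | 11.8 | 90.0 |
| 3.00 | 11.6 | 90.5 |
| 4.00 | 12.0 | 90.4 |

(standard deviation of a reading: 0.5 percentage points)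

- what was read earlier has a scatter of 0.5 percentage points, one standard deviation
- steps under discussion: substrate + target -> 2 target; substrate -> target; target <-> isomer of the product

* the best flask by share of target in all that became target or isomer of the product; "all alike" if 1.5 percentage points covers them all (violet / amber / all alike)
* share of target in all that became target or isomer of the product, violet
* share of target in all that became target or isomer of the product, amber

The plateau reader holds that each flask is simply at equilibrium between target and isomer of the product, which is thermodynamic control. The last readings give isomer of the product over target as 7.93 in winter and 2.57 in dusk. Violet lies below winter by half the distance that dusk lies above it, so he multiplies winter's ratio by the square root of the ratio between the two, and that gives violet a target share of 6.70%.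

The clock counter answers that equilibrium takes time, and that the cold flask must be asked how much it has had. The fall of target towards its plateau in the winter run gives a rate of 2.72 min⁻¹, while the first dusk reading, set against the whole gap, gives about 18.0 min⁻¹. The same square-root step downwards gives violet a relaxation half-life of 0.655 min, the time in which the gap between target's share and its equilibrium share shrinks by a factor 2.

The forecast says “Autocatalytic consumption takes about 0.3 min”, and with that allowance of 0.300 min violet gets 4.13 half-lives. From a start taken as pure target, my count leaves a share of 12.0%. The forecast, on the counter's side, says 13% for violet, a little above my figure, and 36.5% for amber, so it names amber as best. Amber is not in dispute, since the half-life I reckon from the dusk run, 2.31 s at a temperature colder than amber's, is far shorter than the asked time.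

The flask gives amber as best, at 36.7% against 15.1% for violet, which is well above the plateau reader's figure. Between 1.50 min and 3.00 min, violet's target was still falling, from 38.9% to 15.9% of the charge, while amber's stood at 38.6%.

    substrate + target → 2 target (k = 0.210 L mol⁻¹ s⁻¹, Ea = 43.0 kJ mol⁻¹)
    substrate → target (k = 1.60 × 10⁻⁴ s⁻¹, Ea = 83.0 kJ mol⁻¹)
    target ⇌ isomer of the product (K = 15.0, k = 0.0130 s⁻¹, Ea = 78.0 kJ mol⁻¹, ΔH = −43.0 kJ mol⁻¹)
    (constants at −20 °C)

The plateau reader's region shows in violet read at 8.0 min, where the count reaches 11.8 half-lives of 0.655 min, so the rule leaves a share of 6.73%, and that flask gives 6.39%.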